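## Retrosynthetic overview

1. Last step: the C6–C7 bond is formed by a ring-closing allylboration of an enal, which closes the 10-membered carbocycle and, by lactonisation, the α-methylene lactone.
2. Before that: the 3(2H)-furanone comes from gold-catalysed cycloisomerisation of a γ-hydroxy alkynone, itself assembled from a terminal alkyne, CO and (Z)-3-iodobut-2-enal.
3. The C8 methacrylate and C9 acetate come from a trans vinyl epoxide: SN2 opening by methacrylic acid (inversion at C8), then acetylation. C10 is set by chelation-controlled ethynylation of the epoxy ketone.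
4. C8 and C9, the first stereocentres, come from organocatalytic epoxidation of (E)-4-oxopent-2-enal (from 2-methylfuran), telescoped with an olefination that brings in C11–C13.
5. Ring order: oxirane (temporary), then furanone, then carbocycle and lactone together.

Assumption: the SMILES is taken literally, i.e. (4Z,6S,7S,8S,9S,10R) in germacrane numbering (C1–C15, used throughout) with a cis-fused 6,12-lactone.

## Route

Step 1
Reactants: 1 2-methylfuran
Product: 3 (2E)-4-oxopent-2-enal, via (2Z)-4-oxopent-2-enal 2 (not isolated)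
Conditions: NBS, NaHCO3, acetone/H2O (10:1), −15 °C; then pyridine (cat.), rt
Reagents that add atoms: water, O
Why: Bromine–water oxidative ring opening of the furan gives the cis-enedione, which pyridine isomerises to the trans isomer; no stereocentre is formed.

Step 2
Reactants: 3 (2E)-4-oxopent-2-enal; 4 ethyl 2-(diethoxyphosphoryl)prop-2-enoate; 5 (4-methoxyphenyl)methanol
Product: 8 ethyl (2E)-3-[(2R,3S)-3-acetyloxiran-2-yl]-2-{[(4-methoxyphenyl)methoxy]methyl}prop-2-enoate, via epoxy aldehyde 6 (not isolated), via phosphonate carbanion 7 (not isolated)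
Conditions: 3, (S)-2-{bis[3,5-bis(trifluoromethyl)phenyl][(trimethylsilyl)oxy]methyl}pyrrolidine (10 mol %), H2O2 (35% aq, 1.2 equiv), CH2Cl2, rt, then dried (MgSO4); separately 5, NaH, THF, 0 °C, then 4, −78 °C; solutions combined, −78 to 0 °C
Reagents that add atoms: hydrogen peroxide, OO
Why: Iminium-catalysed epoxidation of an enal (Jørgensen–Hayashi type) delivers peroxide to the β-carbon on the face opposite the diaryl(silyloxy)methyl group and enamine closure gives the trans (2S,3S)-epoxy aldehyde (C8 and C9, the first stereocentres), which is trapped at the aldehyde only by an oxa-Michael-triggered Horner–Wadsworth–Emmons olefination that gives mainly the E enoate (C8 trans to the ester).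

Step 3
Reactants: 8 ethyl (2E)-3-[(2R,3S)-3-acetyloxiran-2-yl]-2-{[(4-methoxyphenyl)methoxy]methyl}prop-2-enoate; 9 ethynylmagnesium bromide
Product: 10 ethyl (2E)-3-{(2R,3S)-3-[(2S)-2-hydroxybut-3-yn-2-yl]oxiran-2-yl}-2-{[(4-methoxyphenyl)methoxy]methyl}prop-2-enoate
Conditions: 9 (1.3 equiv, 0.5 M in THF), CH2Cl2, −78 °C; aq NH4Cl
Reagents that add atoms: none
Why: Cram-chelate addition: magnesium bridges the ketone and oxirane oxygens and the acetylide attacks the ketone anti to C8, which sets C10 with the C9–O/C10–O syn relationship, the ketone reacting far faster than the ester at −78 °C.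

Step 4
Reactants: 10 ethyl (2E)-3-{(2R,3S)-3-[(2S)-2-hydroxybut-3-yn-2-yl]oxiran-2-yl}-2-{[(4-methoxyphenyl)methoxy]methyl}prop-2-enoate; 11 2-methylprop-2-enoic acid; 12 acetic anhydride
Product: 14 ethyl (2E,4S,5S,6S)-5-acetoxy-6-hydroxy-2-{[(4-methoxyphenyl)methoxy]methyl}-6-methyl-4-[(2-methylprop-2-enoyl)oxy]oct-2-en-7-ynoate, via hydroxy methacrylate 13 (not isolated)
Conditions: 11 (3 equiv), Ti(OiPr)4 (1.5 equiv), CH2Cl2, 0 °C to rt; aq tartaric acid; crude 13, 12, pyridine, DMAP (cat.), CH2Cl2, 0 °C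
Reagents that add atoms: none
Why: Titanium-assisted acidolysis of a 2,3-epoxy alcohol (Sharpless-type C3 opening, here directed by the C10 alkoxide and reinforced by the allylic position) is an SN2 attack of methacrylate at C8 with inversion, which gives the anti C8/C9 pattern, and the freed C9 hydroxyl is acetylated at once to forestall acyl migration while the tertiary C10 hydroxyl stays free.

Step 5
Reactants: 15 but-2-yn-1-ol
Product: 16 (2Z)-3-iodobut-2-en-1-ol
Conditions: NaAlH2(OCH2CH2OMe)2, THF, 0 °C; then I2, −78 °C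
Reagents that add atoms: iodine, [I][I]
Why: Hydroxyl-directed trans-hydroalumination puts aluminium on C3 and iodinolysis with retention gives the Z vinyl iodide.

Step 6
Reactants: 16 (2Z)-3-iodobut-2-en-1-ol
Product: 17 (2Z)-3-iodobut-2-enal
Conditions: MnO2, CH2Cl2, rt
Reagents that add atoms: none
Why: Neutral allylic alcohol oxidation gives the enal without Z/E isomerisation.

Step 7
Reactants: 14 ethyl (2E,4S,5S,6S)-5-acetoxy-6-hydroxy-2-{[(4-methoxyphenyl)methoxy]methyl}-6-methyl-4-[(2-methylprop-2-enoyl)oxy]oct-2-en-7-ynoate; 17 (2Z)-3-iodobut-2-enal; 18 carbon monoxide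
Product: 19 ethyl (2E,4S,5S,6S,10Z)-5-acetoxy-6-hydroxy-2-{[(4-methoxyphenyl)methoxy]methyl}-6,10-dimethyl-4-[(2-methylprop-2-enoyl)oxy]-9,12-dioxododeca-2,10-dien-7-ynoate
Conditions: PdCl2(PPh3)2 (5 mol %), Et3N (3 equiv), 18 (1 atm), THF, rt
Reagents that add atoms: none
Why: Carbonylative Sonogashira coupling: the vinyl iodide adds to zerovalent palladium with retention of the Z geometry, CO inserts and the alkyne is acylated, so C3 and both its C–C bonds are made without touching a stereocentre, the hindered electron-poor allylic ester ionising much more slowly than the β-iodo enal reacts.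

Step 8
Reactants: 19 ethyl (2E,4S,5S,6S,10Z)-5-acetoxy-6-hydroxy-2-{[(4-methoxyphenyl)methoxy]methyl}-6,10-dimethyl-4-[(2-methylprop-2-enoyl)oxy]-9,12-dioxododeca-2,10-dien-7-ynoate
Product: 20 ethyl (2E,4S,5S)-5-acetoxy-2-{[(4-methoxyphenyl)methoxy]methyl}-5-{(2R)-2-methyl-3-oxo-5-[(2Z)-4-oxobut-2-en-2-yl]-2,3-dihydrofuran-2-yl}-4-[(2-methylprop-2-enoyl)oxy]pent-2-enoate
Conditions: [(4-CF3C6H4)3P]AuCl (5 mol %), AgOTf (5 mol %), toluene, rt
Reagents that add atoms: none
Why: Gold-catalysed cycloisomerisation of a γ-hydroxy alkynone to a 3(2H)-furanone (formal alkyne hydration and cyclodehydration) never breaks the C10–O bond, so C10 keeps its configuration.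

Step 9
Reactants: 20 ethyl (2E,4S,5S)-5-acetoxy-2-{[(4-methoxyphenyl)methoxy]methyl}-5-{(2R)-2-methyl-3-oxo-5-[(2Z)-4-oxobut-2-en-2-yl]-2,3-dihydrofuran-2-yl}-4-[(2-methylprop-2-enoyl)oxy]pent-2-enoate
Product: 21 ethyl (2E,4S,5S)-5-acetoxy-2-(hydroxymethyl)-5-{(2R)-2-methyl-3-oxo-5-[(2Z)-4-oxobut-2-en-2-yl]-2,3-dihydrofuran-2-yl}-4-[(2-methylprop-2-enoyl)oxy]pent-2-enoate
Conditions: DDQ, CH2Cl2/pH 7 buffer (10:1), 0 °C
Reagents that add atoms: none
Why: Oxidative cleavage of the 4-methoxybenzyl ether leaves the esters, the enal and the furanone untouched.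

Step 10
Reactants: 21 ethyl (2E,4S,5S)-5-acetoxy-2-(hydroxymethyl)-5-{(2R)-2-methyl-3-oxo-5-[(2Z)-4-oxobut-2-en-2-yl]-2,3-dihydrofuran-2-yl}-4-[(2-methylprop-2-enoyl)oxy]pent-2-enoate
Product: 22 ethyl (2E,4S,5S)-5-acetoxy-5-{(2R)-2-methyl-3-oxo-5-[(2Z)-4-oxobut-2-en-2-yl]-2,3-dihydrofuran-2-yl}-4-[(2-methylprop-2-enoyl)oxy]-2-[(4,4,5,5-tetramethyl-1,3,2-dioxaborolan-2-yl)methyl]pent-2-enoate
Conditions: [Pd(MeCN)4](BF4)2 (5 mol %), B2pin2 (1.5 equiv), DMSO/MeOH (4:1), rt
Reagents that add atoms: bis(pinacolato)diboron, CC1(C)OB(OC1(C)C)B1OC(C)(C)C(C)(C)O1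
Why: Palladium-catalysed borylation of a primary allylic alcohol (Miyaura-type, through an allyl-palladium intermediate) delivers boron to the unhindered CH2 terminus and keeps the conjugated E enoate, and the electron-poor allylboronate does not add to the enal without acid.

Step 11
Reactants: 22 ethyl (2E,4S,5S)-5-acetoxy-5-{(2R)-2-methyl-3-oxo-5-[(2Z)-4-oxobut-2-en-2-yl]-2,3-dihydrofuran-2-yl}-4-[(2-methylprop-2-enoyl)oxy]-2-[(4,4,5,5-tetramethyl-1,3,2-dioxaborolan-2-yl)methyl]pent-2-enoate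
Product: 24 (4Z,6S,7S,8S,9S,10R)-9-acetoxy-8-(2-methylprop-2-enoyloxy)-1-oxo-3,10-epoxygermacra-2,4,11(13)-trien-12,6-olide (the target), via cyclic borate 23 (not isolated)
Conditions: (R)-3,3'-bis(2,4,6-triisopropylphenyl)-1,1'-binaphthyl-2,2'-diyl N-triflyl phosphoramide (10 mol %), 4 Å MS, toluene (1 mM), 0 °C to rt; aq NaHCO3
Reagents that add atoms: none
Why: Proposed new method: a chiral Brønsted acid-catalysed ring-closing allylboration of an electron-poor 2-(alkoxycarbonyl)allyl pinacolboronate, in which the acid hydrogen-bonds to a boronate oxygen (raising the Lewis acidity of boron) and orients the formyl group, so that C7 adds to C6 through a closed chair transition state with the C8 substituent (cis to CH2B) axial and the enal residue equatorial, which gives the syn adduct and hence the cis lactone; the (R)-acid selects the aldehyde face that gives 6S and the substrate agrees (C8–H eclipses the alkene and the aldehyde approaches anti to the C9 branch, giving 7S); no carbanionic allyl metal is formed, so the C8 acyloxy group cannot be lost by 1,4-elimination, and the borate 23 lactonises onto the ethyl ester under the same acid; closest known reaction types are the chiral phosphoric acid-catalysed allylboration of aldehydes with allyl pinacolboronate and the strong-acid-catalysed addition of 2-alkoxycarbonyl allylboronates to aldehydes with in situ lactonisation.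

## Compound list

1 | 2-methylfuran | Cc1ccco1 | starting material
2 | (2Z)-4-oxopent-2-enal | CC(=O)/C=C\C=O | intermediate
3 | (2E)-4-oxopent-2-enal | CC(=O)/C=C/C=O | intermediate
4 | ethyl 2-(diethoxyphosphoryl)prop-2-enoate | C=C(C(=O)OCC)P(=O)(OCC)OCC | starting material
5 | (4-methoxyphenyl)methanol | COc1ccc(CO)cc1 | starting material
6 | (2S,3S)-3-acetyloxirane-2-carbaldehyde | CC(=O)[C@H]1O[C@@H]1C=O | intermediate
7 | sodium salt of the carbanion of ethyl 2-(diethoxyphosphoryl)-3-[(4-methoxyphenyl)methoxy]propanoate | CCOC(=O)[C-](COCc1ccc(OC)cc1)P(=O)(OCC)OCC.[Na+] | intermediate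
8 | ethyl (2E)-3-[(2R,3S)-3-acetyloxiran-2-yl]-2-{[(4-methoxyphenyl)methoxy]methyl}prop-2-enoate | CCOC(=O)/C(COCc1ccc(OC)cc1)=C/[C@H]1O[C@@H]1C(C)=O | intermediate
9 | ethynylmagnesium bromide | C#C[Mg]Br | starting material
10 | ethyl (2E)-3-{(2R,3S)-3-[(2S)-2-hydroxybut-3-yn-2-yl]oxiran-2-yl}-2-{[(4-methoxyphenyl)methoxy]methyl}prop-2-enoate | CCOC(=O)/C(COCc1ccc(OC)cc1)=C/[C@H]1O[C@@H]1[C@@](C)(O)C#C | intermediate
11 | 2-methylprop-2-enoic acid (methacrylic acid) | CC(=C)C(=O)O | starting material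
12 | acetic anhydride | CC(=O)OC(C)=O | starting material
13 | ethyl (2E,4S,5S,6S)-5,6-dihydroxy-2-{[(4-methoxyphenyl)methoxy]methyl}-6-methyl-4-[(2-methylprop-2-enoyl)oxy]oct-2-en-7-ynoate | CCOC(=O)/C(COCc1ccc(OC)cc1)=C/[C@H](OC(=O)C(C)=C)[C@H](O)[C@@](C)(O)C#C | intermediate
14 | ethyl (2E,4S,5S,6S)-5-acetoxy-6-hydroxy-2-{[(4-methoxyphenyl)methoxy]methyl}-6-methyl-4-[(2-methylprop-2-enoyl)oxy]oct-2-en-7-ynoate | CCOC(=O)/C(COCc1ccc(OC)cc1)=C/[C@H](OC(=O)C(C)=C)[C@H](OC(C)=O)[C@@](C)(O)C#C | intermediate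
15 | but-2-yn-1-ol | CC#CCO | starting material
16 | (2Z)-3-iodobut-2-en-1-ol | C/C(I)=C/CO | intermediate
17 | (2Z)-3-iodobut-2-enal | C/C(I)=C/C=O | intermediate
18 | carbon monoxide | [C-]#[O+] | starting material
19 | ethyl (2E,4S,5S,6S,10Z)-5-acetoxy-6-hydroxy-2-{[(4-methoxyphenyl)methoxy]methyl}-6,10-dimethyl-4-[(2-methylprop-2-enoyl)oxy]-9,12-dioxododeca-2,10-dien-7-ynoate | CCOC(=O)/C(COCc1ccc(OC)cc1)=C/[C@H](OC(=O)C(C)=C)[C@H](OC(C)=O)[C@@](C)(O)C#CC(=O)/C(C)=C\C=O | intermediate
20 | ethyl (2E,4S,5S)-5-acetoxy-2-{[(4-methoxyphenyl)methoxy]methyl}-5-{(2R)-2-methyl-3-oxo-5-[(2Z)-4-oxobut-2-en-2-yl]-2,3-dihydrofuran-2-yl}-4-[(2-methylprop-2-enoyl)oxy]pent-2-enoate | CCOC(=O)/C(COCc1ccc(OC)cc1)=C/[C@H](OC(=O)C(C)=C)[C@H](OC(C)=O)[C@@]1(C)OC(=CC1=O)/C(C)=C\C=O | intermediate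
21 | ethyl (2E,4S,5S)-5-acetoxy-2-(hydroxymethyl)-5-{(2R)-2-methyl-3-oxo-5-[(2Z)-4-oxobut-2-en-2-yl]-2,3-dihydrofuran-2-yl}-4-[(2-methylprop-2-enoyl)oxy]pent-2-enoate | CCOC(=O)/C(CO)=C/[C@H](OC(=O)C(C)=C)[C@H](OC(C)=O)[C@@]1(C)OC(=CC1=O)/C(C)=C\C=O | intermediate
22 | ethyl (2E,4S,5S)-5-acetoxy-5-{(2R)-2-methyl-3-oxo-5-[(2Z)-4-oxobut-2-en-2-yl]-2,3-dihydrofuran-2-yl}-4-[(2-methylprop-2-enoyl)oxy]-2-[(4,4,5,5-tetramethyl-1,3,2-dioxaborolan-2-yl)methyl]pent-2-enoate | CCOC(=O)/C(CB1OC(C)(C)C(C)(C)O1)=C/[C@H](OC(=O)C(C)=C)[C@H](OC(C)=O)[C@@]1(C)OC(=CC1=O)/C(C)=C\C=O | intermediate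
23 | ethyl 2-[(4Z,6S,7S,8S,9S,10R)-9-acetoxy-8-(2-methylprop-2-enoyloxy)-1-oxo-6-[(4,4,5,5-tetramethyl-1,3,2-dioxaborolan-2-yl)oxy]-3,10-epoxygermacra-2,4-dien-7-yl]prop-2-enoate | C=C(C)C(=O)O[C@H]1[C@@H](C(=C)C(=O)OCC)[C@@H](OB2OC(C)(C)C(C)(C)O2)/C=C(/C)C2=CC(=O)[C@](C)(O2)[C@H]1OC(C)=O | intermediate
24 | (4Z,6S,7S,8S,9S,10R)-9-acetoxy-8-(2-methylprop-2-enoyloxy)-1-oxo-3,10-epoxygermacra-2,4,11(13)-trien-12,6-olide (CNP0365569.3) | C=C(C)C(=O)O[C@H]1[C@H]2C(=C)C(=O)O[C@H]2/C=C(/C)C2=CC(=O)[C@](C)(O2)[C@H]1OC(C)=O | target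

## Step count and risks

Total steps: 11. Longest linear sequence: 9 (steps 1–4 and 7–11).

**Step 11 (the proposed new step).** The risks are a slow or mismatched catalyst–substrate pairing, an uncatalysed background cyclisation with lower selectivity, and ring strain in the closing transition state. The fallback is known chemistry with a different allyl-transfer manifold and sets out from 21. NBS/Me2S (CH2Cl2, −20 °C) converts the allylic alcohol into the allylic bromide ethyl (2Z,4S,5S)-5-acetoxy-2-(bromomethyl)-5-{(2R)-2-methyl-3-oxo-5-[(2Z)-4-oxobut-2-en-2-yl]-2,3-dihydrofuran-2-yl}-4-[(2-methylprop-2-enoyl)oxy]pent-2-enoate F1. Indium powder in THF/H2O at 1 mM (Barbier conditions, so that the allylindium is trapped by the tethered aldehyde as it forms) closes the ring to the hydroxy ester ethyl 2-[(4Z,6S,7S,8S,9S,10R)-9-acetoxy-6-hydroxy-8-(2-methylprop-2-enoyloxy)-1-oxo-3,10-epoxygermacra-2,4-dien-7-yl]prop-2-enoate F2. This lactonises with TsOH (cat.) and comes back to the route at 24. The Barbier allylation–lactonisation of 2-(bromomethyl)alk-2-enoates is syn-selective through a cyclic transition state, but here facial control rests on the substrate alone and some 1,4-elimination of the C8 ester must be expected.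

**Step 2.** The epoxy keto aldehyde 6 is small, electrophilic and base-sensitive, and the olefination of an α-substituted phosphonate may give too much Z isomer. The fallback reverses the order and sets out from 3. Carbanion 7 is added to 3 itself (olefination at the aldehyde) to give ethyl (2E,4E)-2-{[(4-methoxyphenyl)methoxy]methyl}-6-oxohepta-2,4-dienoate F3. Its enone double bond is then epoxidised with H2O2 under iminium catalysis by a cinchona-derived primary amine salt (9-amino-9-deoxy-epi-quinine trifluoroacetate or its pseudo-enantiomer, whichever gives the (2R,3S)-oxirane), a known asymmetric epoxidation of acyclic enones. This comes back to the route at 8.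

**Step 7.** Direct (non-carbonylative) coupling can compete with CO insertion for the very reactive β-iodo enal, and zerovalent palladium may ionise the allylic methacrylate. The fallback avoids palladium and CO and sets out from 14. Commercial 3-methylfuran-2(5H)-one is reduced (iBu2AlH, CH2Cl2, −78 °C) to the lactol 3-methyl-2,5-dihydrofuran-2-ol F4. The zinc acetylide of 14 (ZnMe2, toluene, rt) adds to the open hydroxy-enal form of F4 to give the diol ethyl (2E,4S,5S,6S,10Z)-5-acetoxy-6,9,12-trihydroxy-2-{[(4-methoxyphenyl)methoxy]methyl}-6,10-dimethyl-4-[(2-methylprop-2-enoyl)oxy]dodeca-2,10-dien-7-ynoate F5 (both C9 epimers). MnO2 then oxidises the propargylic/allylic secondary alcohol and the primary allylic alcohol together and comes back to the route at 19.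

## Further compounds

F1 | step 11 | ethyl (2Z,4S,5S)-5-acetoxy-2-(bromomethyl)-5-{(2R)-2-methyl-3-oxo-5-[(2Z)-4-oxobut-2-en-2-yl]-2,3-dihydrofuran-2-yl}-4-[(2-methylprop-2-enoyl)oxy]pent-2-enoate | CCOC(=O)/C(CBr)=C/[C@H](OC(=O)C(C)=C)[C@H](OC(C)=O)[C@@]1(C)OC(=CC1=O)/C(C)=C\C=O
F2 | step 11 | ethyl 2-[(4Z,6S,7S,8S,9S,10R)-9-acetoxy-6-hydroxy-8-(2-methylprop-2-enoyloxy)-1-oxo-3,10-epoxygermacra-2,4-dien-7-yl]prop-2-enoate | C=C(C)C(=O)O[C@H]1[C@@H](C(=C)C(=O)OCC)[C@@H](O)/C=C(/C)C2=CC(=O)[C@](C)(O2)[C@H]1OC(C)=O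
F3 | step 2 | ethyl (2E,4E)-2-{[(4-methoxyphenyl)methoxy]methyl}-6-oxohepta-2,4-dienoate | CCOC(=O)/C(COCc1ccc(OC)cc1)=C/C=C/C(C)=O
F4 | step 7 | 3-methyl-2,5-dihydrofuran-2-ol | CC1=CCOC1O
F5 | step 7 | ethyl (2E,4S,5S,6S,10Z)-5-acetoxy-6,9,12-trihydroxy-2-{[(4-methoxyphenyl)methoxy]methyl}-6,10-dimethyl-4-[(2-methylprop-2-enoyl)oxy]dodeca-2,10-dien-7-ynoate | CCOC(=O)/C(COCc1ccc(OC)cc1)=C/[C@H](OC(=O)C(C)=C)[C@H](OC(C)=O)[C@@](C)(O)C#CC(O)/C(C)=C\CO
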